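The constants used here were chosen freely; no experiment stands behind them.

A single-handed partner takes the two mirror-image substrates at different speeds, and the ratio of those speeds says how the product divides while the two substrates stand equal.

| setting | autumn | dawn | summer |
|---|---|---|---|
| left-handed substrate | 20 mM | 20 mM | 20 mM |
| partner | 2.00 equiv | 2.00 equiv | 2.00 equiv |
| precatalyst | 13 mol% | 13 mol% | 13 mol% |
| right-handed substrate | 20 mM | 20 mM | 20 mM |
| temperature | 110 °C | 50 °C | 80 °C |
| time | 15 d | 15 d | 15 d |

    partner + left-handed substrate → left-handed product (k1 = 0.263 M⁻¹ h⁻¹, Ea1 = 87.0 kJ mol⁻¹)
    partner + right-handed substrate → right-handed product (k2 = 0.157 M⁻¹ h⁻¹, Ea2 = 102 kJ mol⁻¹)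
    left-handed substrate + racemization catalyst ⇌ right-handed substrate + racemization catalyst, rate k3*[racemization catalyst]*[left-handed substrate] forward; the back reaction follows from the equilibrium constant (k3 = 9.49 M⁻¹ h⁻¹, Ea3 = 88.0 kJ mol⁻¹)
    partner + precatalyst → racemization catalyst + spent reagent (k4 = 1.74 M⁻¹ h⁻¹, Ea4 = 67.0 kJ mol⁻¹)
    (constants at 110 °C)

- partner is single-handed; left-handed substrate and right-handed substrate are mirror images of each other, charged as a racemate, each of them at the stated concentration
- all constants are for 110 °C and move with temperature by the activation energies
- the handed part of partner does not stay in what it makes, so the products of the two hands are mirror images too

- the flask that comes out highest in amount of left-handed product, in percent of the left-handed substrate and right-handed substrate together charged, or "all alike" when all lie within 1.5 percentage points (autumn / dawn / summer / all alike)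
- left-handed product at the end, in percent of the left-handed substrate and right-handed substrate together charged, autumn
- left-handed product at the end, in percent of the left-handed substrate and right-handed substrate together charged, dawn
- left-handed product at the end, in percent of the left-handed substrate and right-handed substrate together charged, summer

In autumn, at 110 °C, the left-hand constant beats the right-hand one by the selectivity factor 1.68. While the hands stand equal, the product divides by the left share, the left-hand constant over the sum of both constants at the flask's temperature: 62.6%.

But in autumn the left hand is eaten faster, so the hands drift apart unless racemization refills it. In autumn the catalyst, once formed from the whole of the precatalyst, closes the gap at 0.0493 h⁻¹, while partner at its charge consumes left-handed substrate at 0.0105 h⁻¹, so the refill wins. The left hand then lags the right by about 8.59% of itself, a figure reckoned with partner at its charge, and that lowers the share. A further doubt is the catalyst's delay, yet activation in autumn takes about 14.4 h, far shorter than the run.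

How much reacts in autumn? Partner, the limiting reagent, matches the substrate charge, less the 6.50% of that charge lost to precatalyst. Equal amounts consuming each other leave one over one plus 3.02, the mean constant times partner charge times time. The partner's shortfall lifts that remainder by half the gap, to 28.1%. So about 71.9% converts, and this reckoning puts left-handed product at 43.5% with the whole lag and at 45.0% without it.

At the cold end, in dawn, activation needs about 713 h, longer than the run, so this reckoning sets the refill aside. The left hand, half the charge, then simply decays, giving about 1.19%. Summer lies between the ends. Without refill and with partner held at its charge it gives 15.5%, but partner falls and refill arrives, and this reckoning stops there.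

The forecast names autumn, with 44.2% for autumn, 1.15% for dawn and 13.7% for summer. In autumn its hand difference “sits at quasi-steady state”. Its summer figure stands below the rough one above.

The flasks give 44.3% in autumn, 1.15% in dawn and 13.7% in summer, so autumn comes out highest, and the forecast holds.

At 15.0 d autumn holds 44.3% left-handed product against 27.7% right-handed, a left share of 61.6%, just under the reckoned 62.6%. The largest single effect on the gap of 43 percentage points between autumn and dawn is what temperature does to the left-hand step: with that step's constant kept from moving with temperature, the gap becomes −0.59 points. The neighbour of summer at 105 °C has a reckoned left share of 64.1%, and its 40.4% against 23.9% reads 62.9%.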